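**Plan**

Ring numbering used throughout: O1–C2(aryl)–C3(CH2OH)–C4(aroyl)–C5H2.
Retrosynthesis cuts, in this order: the aryl–C(=O) bond of the C4 arm (aldehyde + aryl Grignard reagent, with the C3 arm at the ester level), the ring bond C2–C3, and the ether bond O1–C2 (benzylic electrophile + hydroxymethyl lactone).
Enabling feature: C2 is a benzylic ether carbon whose C–H lies five atoms from C3 once O1–C5 exists as an ArCH2–O–CH2 ether, and the one-carbon arms on C3 and C4 can be joined as a γ-lactone (C3–C(=O)–O–CH2–C4), which makes C3 the diazo-bearing α-carbon.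
Forward: the lactone ring is present from the start; the ether tether is attached, the diazo group is introduced, and the oxolane is closed onto the lactone by Rh(II) carbene 1,5 C–H insertion (cis-fused bicycle). The lactone is then opened, the C4 arm oxidised and arylated, the C3 arm reduced, the benzylic alcohol oxidised and the phenols freed.
Stereochemistry: C4 comes from (R)-paraconic acid. C2 is set in the insertion (aryl endo, cis to the C4 arm). C3 is formed cis by the ring fusion and is then inverted by base equilibration of the opened ester to the 2,3-trans/3,4-trans array.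

Key step: step 5

Assumption: (R)-paraconic acid is taken as purchasable as the single enantiomer (otherwise it is reachable from the racemate by classical resolution); 2-benzyloxy-4-bromoanisole and (3-benzyloxy-4-methoxyphenyl)methanol are taken as catalogue compounds.
Remark: the insertion is planned on its expected kinetic outcome for this substrate class, aryl on the concave face (all-cis 8). This already has the C2/C4 relationship of the target, and step 6 supplies the C3 configuration.

**Route**

Step 1
Reactants: 1 (R)-paraconic acid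
Product: 2 (S)-4-(hydroxymethyl)oxolan-2-one
Conditions: BH3·SMe2 (1.2 equiv), THF, 0 °C → rt; MeOH quench, evaporation
Reagents that add atoms: none
Why: Chemoselective borane reduction of the carboxylic acid, which borane attacks far faster than the γ-lactone; the stereocentre is not involved (R becomes S only through the CIP ranking), and the neutral work-up avoids the base-induced acyl shift between the two CH2O arms that would racemise 2.

Step 2
Reactants: 3 (3-benzyloxy-4-methoxyphenyl)methanol
Product: 4 (3-benzyloxy-4-methoxyphenyl)methyl 2,2,2-trichloroacetimidate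
Conditions: Cl3CCN, DBU (cat.), CH2Cl2, 0 °C
Reagents that add atoms: trichloroacetonitrile, ClC(Cl)(Cl)C#N
Why: Base-catalysed addition of the benzylic alkoxide to trichloroacetonitrile (trichloroacetimidate formation), routine for electron-rich benzyl alcohols.

Step 3
Reactants: 2 (S)-4-(hydroxymethyl)oxolan-2-one; 4 (3-benzyloxy-4-methoxyphenyl)methyl 2,2,2-trichloroacetimidate
Product: 5 (S)-4-{[(3-benzyloxy-4-methoxyphenyl)methoxy]methyl}oxolan-2-one
Conditions: CSA (5 mol %), CH2Cl2, 0 °C → rt
Reagents that add atoms: none
Why: Acid-catalysed O-alkylation with a benzylic trichloroacetimidate (the protocol used for para-methoxybenzyl ethers): the para-methoxy-stabilised benzylic cation is captured by the primary alcohol and trichloroacetamide leaves, with no base present that could move the lactone between the two CH2O arms.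

Step 4
Reactants: 5 (S)-4-{[(3-benzyloxy-4-methoxyphenyl)methoxy]methyl}oxolan-2-one
Product: 7 (S)-3-diazo-4-{[(3-benzyloxy-4-methoxyphenyl)methoxy]methyl}oxolan-2-one, via trifluoroacetyl lactone 6 (not isolated)
Conditions: LiHMDS, THF, −78 °C; CF3CO2CH2CF3; 5% HCl wash; crude into p-ABSA, Et3N, H2O (1 equiv), MeCN, rt
Reagents that add atoms: 2,2,2-trifluoroethyl trifluoroacetate, O=C(OCC(F)(F)F)C(F)(F)F (trifluoroacetyl group of 6 only); 4-acetamidobenzenesulfonyl azide, CC(=O)Nc1ccc(cc1)S(=O)(=O)N=[N+]=[N-] (the two diazo nitrogens of 7)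
Why: Danheiser detrifluoroacetylative diazo transfer: Claisen trifluoroacetylation of the lactone lithium enolate activates the α-carbon, and the sulfonyl azide then delivers N2 while the trifluoroacetyl group leaves on the sulfonamide; the C4 centre is β to the carbonyl and is not touched.

Step 5
Reactants: 7 (S)-3-diazo-4-{[(3-benzyloxy-4-methoxyphenyl)methoxy]methyl}oxolan-2-one
Product: 8 (1R,5S,8S)-8-(3-benzyloxy-4-methoxyphenyl)-3,7-dioxabicyclo[3.3.0]octan-2-one (cis-fused; aryl endo, on the same face of the oxolane as both lactone carbons)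
Conditions: Rh2(OAc)4 (2 mol %), CH2Cl2, rt → 40 °C, slow addition of 7
Reagents that add atoms: none
Why: Rh2(OAc)4 extrudes N2 from 7 to give an electrophilic rhodium carbene at the lactone α-carbon (future C3), which inserts in a concerted, asynchronous three-centre fashion into one ArCH2–O C–H bond (future C2), a bond made hydridic by the ether oxygen and the para-methoxyaryl ring; the closest known reaction type is the Rh(II)-catalysed 1,5 C–H insertion of β-(arylmethoxymethyl)-α-diazo-γ-butyrolactones to aryl furofuranones. The oxolane closes by 1,5-insertion, a five-membered ring formed through a chair-like six-centre transition state that includes the migrating hydrogen, with C2–C3 as the new skeletal bond. C3 (C1 of the bicycle) is controlled by the tether, because the side chain on the pre-set C4 centre can reach the carbene only on its own face of the lactone, so the ring fusion must be cis. C2 (C8) is controlled by the transition-state preference of the aryl group to turn away from the rhodium carboxylate wall and toward the lactone carbonyl, which should place it on the concave face, cis to both arms; this kinetic all-cis product has the C2/C4 relationship of the target, and C3 is corrected in step 6. The step needs 1,5-insertion to outrun 1,2-hydride shift from C4–H, carbene dimerisation and attack on the arene, which the doubly activated C–H bond, the five-membered geometry and slow addition of 7 should secure; the PhCH2O C–H bonds and a four-membered oxonium ylide are out of geometric reach.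

Step 6
Reactants: 8 (1R,5S,8S)-8-(3-benzyloxy-4-methoxyphenyl)-3,7-dioxabicyclo[3.3.0]octan-2-one
Product: 10 methyl (2S,3S,4R)-2-(3-benzyloxy-4-methoxyphenyl)-4-(hydroxymethyl)oxolane-3-carboxylate, via all-cis hydroxy ester 9 (not isolated)
Conditions: NaOMe (0.5 equiv), MeOH, rt → 50 °C; AcOH at 0 °C
Reagents that add atoms: methanol, CO (delivered as methoxide)
Why: Methoxide-mediated lactone methanolysis coupled with thermodynamic α-epimerisation of the ester: the open cis ester 9 enolises and reprotonates to put the C3 ester trans to both the C2 aryl and the C4 CH2OH, and this isomer cannot re-lactonise (a trans-fused bicyclo[3.3.0] lactone is too strained), so the equilibrium should drain to 10, while C2 and C4 carry no acidic hydrogen.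

Step 7
Reactants: 10 methyl (2S,3S,4R)-2-(3-benzyloxy-4-methoxyphenyl)-4-(hydroxymethyl)oxolane-3-carboxylate
Product: 11 methyl (2S,3S,4S)-2-(3-benzyloxy-4-methoxyphenyl)-4-formyloxolane-3-carboxylate
Conditions: Dess–Martin periodinane, CH2Cl2, 0 °C → rt; used crude
Reagents that add atoms: none
Why: Dess–Martin oxidation of the primary alcohol to the aldehyde under non-basic conditions, so that the β-alkoxy aldehyde should neither eliminate nor over-oxidise; C4 already sits trans to C3, the favoured arrangement, should it enolise.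

Step 8
Reactants: 11 methyl (2S,3S,4S)-2-(3-benzyloxy-4-methoxyphenyl)-4-formyloxolane-3-carboxylate; 12 2-benzyloxy-4-bromoanisole
Product: 14 methyl (2S,3S,4S)-2-(3-benzyloxy-4-methoxyphenyl)-4-[(3-benzyloxy-4-methoxyphenyl)(hydroxy)methyl]oxolane-3-carboxylate (both carbinol epimers), via arylmagnesium bromide 13 (not isolated)
Conditions: 12, Mg, I2 (cat.), THF, 40 °C; then 11, THF, −78 °C; H2O, then aq. NH4Cl wash
Reagents that add atoms: magnesium, [Mg] (held in 13 only)
Why: Grignard formation followed by chemoselective 1,2-addition to the aldehyde at −78 °C, where the methyl ester is untouched and addition outpaces enolisation; the new carbinol centre is formed without control, which does not matter because it is oxidised in step 10.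

Step 9
Reactants: 14 methyl (2S,3S,4S)-2-(3-benzyloxy-4-methoxyphenyl)-4-[(3-benzyloxy-4-methoxyphenyl)(hydroxy)methyl]oxolane-3-carboxylate
Product: 15 (3-benzyloxy-4-methoxyphenyl)[(3S,4R,5S)-5-(3-benzyloxy-4-methoxyphenyl)-4-(hydroxymethyl)oxolan-3-yl]methanol (both carbinol epimers)
Conditions: LiAlH4, THF, 0 °C; Fieser work-up
Reagents that add atoms: none
Why: LiAlH4 reduction of the methyl ester to the primary alcohol; the aryl benzyl ethers and the oxolane are inert to hydride and no ring stereocentre is epimerisable here.

Step 10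
Reactants: 15 (3-benzyloxy-4-methoxyphenyl)[(3S,4R,5S)-5-(3-benzyloxy-4-methoxyphenyl)-4-(hydroxymethyl)oxolan-3-yl]methanol
Product: 16 (3-benzyloxy-4-methoxyphenyl)[(3S,4R,5S)-5-(3-benzyloxy-4-methoxyphenyl)-4-(hydroxymethyl)oxolan-3-yl]methanone
Conditions: activated MnO2 (excess), CH2Cl2, rt
Reagents that add atoms: none
Why: Chemoselective MnO2 oxidation of the para-alkoxy-activated benzylic secondary alcohol, which leaves the non-activated primary alcohol alone; the ketone is trans to the CH2OH so no hemiketal forms, and the neutral heterogeneous conditions should not enolise C4.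

Step 11
Reactants: 16 (3-benzyloxy-4-methoxyphenyl)[(3S,4R,5S)-5-(3-benzyloxy-4-methoxyphenyl)-4-(hydroxymethyl)oxolan-3-yl]methanone
Product: 17 (3-hydroxy-4-methoxyphenyl)[(3S,4R,5S)-5-(3-hydroxy-4-methoxyphenyl)-4-(hydroxymethyl)oxolan-3-yl]methanone (CNP0234761.1; C2 S, C3 R, C4 S in the ring numbering of the plan)
Conditions: H2 (1 atm), 10% Pd/C, EtOAc, rt, stopped after two equivalents of H2
Reagents that add atoms: none
Why: Palladium-catalysed hydrogenolysis of the two aryl benzyl ethers, which should be cleaved well before the cyclic benzylic C2–O1 bond or the electron-rich aryl ketone is attacked under these mild neutral conditions.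

**Compound list**

1 | (R)-paraconic acid, (3R)-5-oxooxolane-3-carboxylic acid | OC(=O)[C@H]1COC(=O)C1 | starting material
2 | (S)-4-(hydroxymethyl)oxolan-2-one | OC[C@H]1COC(=O)C1 | intermediate
3 | (3-benzyloxy-4-methoxyphenyl)methanol | COc1ccc(CO)cc1OCc1ccccc1 | starting material
4 | (3-benzyloxy-4-methoxyphenyl)methyl 2,2,2-trichloroacetimidate | COc1ccc(COC(=N)C(Cl)(Cl)Cl)cc1OCc1ccccc1 | intermediate
5 | (S)-4-{[(3-benzyloxy-4-methoxyphenyl)methoxy]methyl}oxolan-2-one | COc1ccc(COC[C@H]2COC(=O)C2)cc1OCc1ccccc1 | intermediate
6 | (4S)-4-{[(3-benzyloxy-4-methoxyphenyl)methoxy]methyl}-3-(trifluoroacetyl)oxolan-2-one (C3 epimers/enol) | COc1ccc(COC[C@H]2COC(=O)C2C(=O)C(F)(F)F)cc1OCc1ccccc1 | intermediate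
7 | (S)-3-diazo-4-{[(3-benzyloxy-4-methoxyphenyl)methoxy]methyl}oxolan-2-one | COc1ccc(COC[C@H]2COC(=O)C2=[N+]=[N-])cc1OCc1ccccc1 | intermediate
8 | (1R,5S,8S)-8-(3-benzyloxy-4-methoxyphenyl)-3,7-dioxabicyclo[3.3.0]octan-2-one (cis-fused, aryl endo) | C1[C@@H]2CO[C@H](c3ccc(OC)c(OCc4ccccc4)c3)[C@@H]2C(=O)O1 | intermediate
9 | methyl (2S,3R,4R)-2-(3-benzyloxy-4-methoxyphenyl)-4-(hydroxymethyl)oxolane-3-carboxylate (all-cis) | OC[C@@H]1CO[C@H](c2ccc(OC)c(OCc3ccccc3)c2)[C@@H]1C(=O)OC | intermediate
10 | methyl (2S,3S,4R)-2-(3-benzyloxy-4-methoxyphenyl)-4-(hydroxymethyl)oxolane-3-carboxylate (2,3-trans, 3,4-trans) | OC[C@@H]1CO[C@H](c2ccc(OC)c(OCc3ccccc3)c2)[C@H]1C(=O)OC | intermediate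
11 | methyl (2S,3S,4S)-2-(3-benzyloxy-4-methoxyphenyl)-4-formyloxolane-3-carboxylate | O=C[C@@H]1CO[C@H](c2ccc(OC)c(OCc3ccccc3)c2)[C@H]1C(=O)OC | intermediate
12 | 2-benzyloxy-4-bromoanisole | COc1ccc(Br)cc1OCc1ccccc1 | starting material
13 | (3-benzyloxy-4-methoxyphenyl)magnesium bromide | COc1ccc([Mg]Br)cc1OCc1ccccc1 | intermediate
14 | methyl (2S,3S,4S)-2-(3-benzyloxy-4-methoxyphenyl)-4-[(3-benzyloxy-4-methoxyphenyl)(hydroxy)methyl]oxolane-3-carboxylate (both carbinol epimers) | OC(c1ccc(OC)c(OCc2ccccc2)c1)[C@@H]3CO[C@H](c4ccc(OC)c(OCc5ccccc5)c4)[C@H]3C(=O)OC | intermediate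
15 | (3-benzyloxy-4-methoxyphenyl)[(3S,4R,5S)-5-(3-benzyloxy-4-methoxyphenyl)-4-(hydroxymethyl)oxolan-3-yl]methanol (both carbinol epimers) | OC(c1ccc(OC)c(OCc2ccccc2)c1)[C@@H]3CO[C@H](c4ccc(OC)c(OCc5ccccc5)c4)[C@H]3CO | intermediate
16 | (3-benzyloxy-4-methoxyphenyl)[(3S,4R,5S)-5-(3-benzyloxy-4-methoxyphenyl)-4-(hydroxymethyl)oxolan-3-yl]methanone | COc1ccc(C(=O)[C@@H]2CO[C@H](c3ccc(OC)c(OCc4ccccc4)c3)[C@H]2CO)cc1OCc1ccccc1 | intermediate
17 | (3-hydroxy-4-methoxyphenyl)[(3S,4R,5S)-5-(3-hydroxy-4-methoxyphenyl)-4-(hydroxymethyl)oxolan-3-yl]methanone | COc1ccc(C(=O)[C@@H]2CO[C@H](c3ccc(OC)c(O)c3)[C@H]2CO)cc1O | target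

**Step count and risks**

Total steps: 11. Longest linear sequence: 10 (1 → 17 through steps 1 and 3–11; step 2 is a one-step side branch).

Step 5 (key step). The carbene may leak into 1,2-hydride shift from C4–H or into dimerisation, or the facial preference at C2 may be weaker than expected, which would cost material or give the wrong C2/C4 relationship. The fallback forms C2–C3 by enolate chemistry and sets C2 by ionic hydrogenation; it sets out from 2 and returns to the route at 8. Compound 2 is silylated (TBSCl, imidazole, CH2Cl2) to (R)-4-({[tert-butyl(dimethyl)silyl]oxy}methyl)oxolan-2-one F1. Its lithium enolate (LiHMDS, THF, −78 °C) is added to commercial 3-benzyloxy-4-methoxybenzaldehyde to give the aldol adduct (4R)-3-[(3-benzyloxy-4-methoxyphenyl)(hydroxy)methyl]-4-({[tert-butyl(dimethyl)silyl]oxy}methyl)oxolan-2-one F2. Dess–Martin oxidation converts this into the β-keto lactone (4R)-3-(3-benzyloxy-4-methoxybenzoyl)-4-({[tert-butyl(dimethyl)silyl]oxy}methyl)oxolan-2-one F3. HF·pyridine removes the silyl group, and the freed CH2OH should close onto the aryl ketone (C3 equilibrates through the enol) to give the cis-fused hemiketal (1R,5S)-8-(3-benzyloxy-4-methoxyphenyl)-8-hydroxy-3,7-dioxabicyclo[3.3.0]octan-2-one F4. Et3SiH with BF3·OEt2 (CH2Cl2, −78 → −20 °C) should then reduce the derived aryl-stabilised oxocarbenium ion from the convex face, which places the aryl group endo and gives 8.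

Step 6. In methanolic methoxide the lactone may stay largely closed, so that the open ester in which C3 can invert is only a minor partner; forcing the reaction invites β-elimination of the ring oxygen O1 from the ester enolate, which would erode the stereochemical integrity. The fallback inverts C3 at the aldehyde oxidation level, where ring–chain tautomerism opens the bicycle without help; it sets out from 8 and returns at 10. DIBAL-H (CH2Cl2, −78 °C) reduces 8 to the lactol (1R,5S,8S)-8-(3-benzyloxy-4-methoxyphenyl)-3,7-dioxabicyclo[3.3.0]octan-2-ol F5. A mild amine base (catalytic pyrrolidine/AcOH, or DBU, rt) should epimerise the open hydroxy aldehyde at C3 to (2S,3S,4R)-2-(3-benzyloxy-4-methoxyphenyl)-4-(hydroxymethyl)oxolane-3-carbaldehyde F6, which cannot close again. Pinnick oxidation (NaClO2, NaH2PO4, 2-methyl-2-butene, tBuOH/H2O) gives (2S,3S,4R)-2-(3-benzyloxy-4-methoxyphenyl)-4-(hydroxymethyl)oxolane-3-carboxylic acid F7, and TMSCHN2 (MeOH/toluene) gives 10.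

Step 3. The acid may trigger self-condensation or rearrangement of the electron-rich imidate before the alcohol captures it, and it may promote the acyl shift between the two CH2O arms of 2, which lowers the enantiomeric purity without showing in the yield. The fallback is a reductive etherification in which the hydroxyl is capped throughout; it sets out from 2 and returns at 5. Compound 2 is silylated under neutral conditions (N,O-bis(trimethylsilyl)acetamide, CH2Cl2) to (R)-4-{[(trimethylsilyl)oxy]methyl}oxolan-2-one F8. This is combined with commercial 3-benzyloxy-4-methoxybenzaldehyde and Et3SiH under catalytic TMSOTf (CH2Cl2, −78 °C); the oxocarbenium ion formed from the aldehyde and the silyl ether is reduced in situ to the benzylic ether 5.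

**Further compounds**

F1 | step 5 | (R)-4-({[tert-butyl(dimethyl)silyl]oxy}methyl)oxolan-2-one | CC(C)(C)[Si](C)(C)OC[C@H]1COC(=O)C1
F2 | step 5 | (4R)-3-[(3-benzyloxy-4-methoxyphenyl)(hydroxy)methyl]-4-({[tert-butyl(dimethyl)silyl]oxy}methyl)oxolan-2-one (mixture at C3 and the carbinol carbon) | CC(C)(C)[Si](C)(C)OC[C@H]1COC(=O)C1C(O)c2ccc(OC)c(OCc3ccccc3)c2
F3 | step 5 | (4R)-3-(3-benzyloxy-4-methoxybenzoyl)-4-({[tert-butyl(dimethyl)silyl]oxy}methyl)oxolan-2-one | CC(C)(C)[Si](C)(C)OC[C@H]1COC(=O)C1C(=O)c2ccc(OC)c(OCc3ccccc3)c2
F4 | step 5 | (1R,5S)-8-(3-benzyloxy-4-methoxyphenyl)-8-hydroxy-3,7-dioxabicyclo[3.3.0]octan-2-one (anomer mixture) | C1[C@@H]2COC(O)(c3ccc(OC)c(OCc4ccccc4)c3)[C@@H]2C(=O)O1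
F5 | step 6 | (1R,5S,8S)-8-(3-benzyloxy-4-methoxyphenyl)-3,7-dioxabicyclo[3.3.0]octan-2-ol (anomer mixture) | C1[C@@H]2CO[C@H](c3ccc(OC)c(OCc4ccccc4)c3)[C@@H]2C(O)O1
F6 | step 6 | (2S,3S,4R)-2-(3-benzyloxy-4-methoxyphenyl)-4-(hydroxymethyl)oxolane-3-carbaldehyde | OC[C@@H]1CO[C@H](c2ccc(OC)c(OCc3ccccc3)c2)[C@H]1C=O
F7 | step 6 | (2S,3S,4R)-2-(3-benzyloxy-4-methoxyphenyl)-4-(hydroxymethyl)oxolane-3-carboxylic acid | OC[C@@H]1CO[C@H](c2ccc(OC)c(OCc3ccccc3)c2)[C@H]1C(=O)O
F8 | step 3 | (R)-4-{[(trimethylsilyl)oxy]methyl}oxolan-2-one | C[Si](C)(C)OC[C@H]1COC(=O)C1
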